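**Plan**

- Retrosynthesis: first one CH2–CH2 bond in the middle of the side chain is cut (made as a C=C by cross-metathesis, then hydrogenated). Then the furan-2(5H)-one ring is opened at O1–C5 and at C2–C3, which takes the C2(=O)–O1 unit out as carbon dioxide.
- Enabling feature: the tetrasubstituted C3=C4 double bond of the furanone holds the vinylic, methyl-bearing C3 and the allylic C5H2 cis. A C3 carbanion with a leaving group on C5 is therefore a three-carbon partner that takes up the C=O of CO2 as the last two ring atoms.
- Forward: anti-carbomagnesiation/iodination of but-2-yn-1-ol fixes that geometry, OH is changed to Cl, and a one-pot lithiation/CO2 annulation closes the only ring. The side chain is then completed by cross-metathesis and hydrogenation.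
- Stereochemistry: the single stereocentre (S, acetoxy carbon) comes from (S)-propylene oxide, opened at its CH2 so that the C–O bond is never broken.

Key step: step 5

Remark: carbon dioxide is counted as a reactant (12); but-3-enylmagnesium bromide is taken as the commercial THF solution.

**Route**

Step 1
Reactants: 1 (S)-propylene oxide [(S)-2-methyloxirane]; 2 but-3-en-1-ylmagnesium bromide
Product: 3 (S)-hept-6-en-2-ol
Conditions: 2 (1.3 equiv), CuI (10 mol%), THF, −30 °C; then 1, −30 → 0 °C; aq NH4Cl
Reagents that add atoms: none
Why: Copper-catalysed Grignard opening of a terminal epoxide is an SN2 attack at the unsubstituted CH2, so the stereocentre of 1 is carried into 3 unchanged as (S).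

Step 2
Reactants: 3 (S)-hept-6-en-2-ol
Product: 4 (S)-hept-6-en-2-yl acetate
Conditions: Ac2O, pyridine, DMAP (cat.), CH2Cl2, 0 °C → rt
Reagents that add atoms: acetic anhydride, CC(=O)OC(C)=O
Why: DMAP-catalysed acylation of a secondary alcohol takes place at oxygen and leaves the configuration of the carbinol carbon untouched.

Step 3
Reactants: 5 11-bromoundec-1-ene; 6 but-2-yn-1-ol
Product: 9 (Z)-3-iodo-2-(undec-10-en-1-yl)but-2-en-1-ol, via undec-10-enylmagnesium bromide 7 (not isolated), via cyclic alkenylmagnesium alkoxide 8 (not isolated)
Conditions: 5, Mg, THF, 40 °C (gives 7, 3 equiv); 6, CuI (10 mol%), THF–toluene, −40 °C → rt; then I2, THF, −78 → 0 °C; aq Na2S2O3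
Reagents that add atoms: iodine, II; magnesium, [Mg] (stays in 7 and 8 only)
Why: The alkoxide-directed, copper-catalysed anti-carbomagnesiation of a propargylic alcohol (Duboudin-type) should deliver the alkyl group to C2 and magnesium to C3 in the five-membered chelate 8, whose C–Mg bond is cleaved by iodine with retention, so that iodine ends up cis to CH2OH (Z).

Step 4
Reactants: 9 (Z)-3-iodo-2-(undec-10-en-1-yl)but-2-en-1-ol
Product: 11 (Z)-12-(chloromethyl)-13-iodotetradeca-1,12-diene, via allylic mesylate 10 (not isolated)
Conditions: MsCl, 2,4,6-collidine, LiCl, DMF, 0 °C → rt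
Reagents that add atoms: lithium chloride, [Li+].[Cl-]; methanesulfonyl chloride, CS(=O)(=O)Cl (its sulfonyl group stays in 10 only; its chloride may also end up in 11)
Why: Collington–Meyers chlorination (mesylate 10, then SN2 by chloride) should convert the primary allylic alcohol into the chloride without allylic transposition, which the fully substituted far end of the alkene disfavours, and without touching the alkenyl iodide.

Step 5
Reactants: 11 (Z)-12-(chloromethyl)-13-iodotetradeca-1,12-diene; 12 carbon dioxide
Product: 15 3-methyl-4-(undec-10-en-1-yl)furan-2(5H)-one, via chloroalkenyllithium 13 (not isolated), via lithium chlorobutenoate 14 (not isolated)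
Conditions: t-BuLi (2.1 equiv), Et2O, −78 °C; CO2 (dry gas, excess), −78 → 0 °C; then THF–DMPU, 50 °C
Reagents that add atoms: none
Why: Iodine–lithium exchange with tert-butyllithium at −78 °C should be far faster than any attack on the primary allylic chloride and should give the alkenyllithium 13 with retention of the double-bond geometry, which carbon dioxide traps at the vinylic carbon to form the C2–C3 bond of the furanone as the carboxylate 14. Because step 3 placed iodine and the CH2X group cis on the tetrasubstituted alkene, the carboxylate oxygen of 14 is held next to the allylic CH2Cl and should displace chloride on warming, forming the O1–C5 bond. The closest known reaction types are the carboxylation of alkenyllithiums and the lactonisation of (Z)-γ-halo-α,β-unsaturated carboxylates to butenolides, run here in one flask as an anionic (3+2) annulation in which 11 serves as a vinyl-anion/allyl-cation synthon and CO2 as the two-atom partner. The furanone ring closes in the 5-exo-tet mode. No stereocentre is formed, and the alkene geometry needed for closure is fixed by the substrate. The selectivity needed is exchange at iodine in preference to substitution, elimination or exchange at the allylic chloride, which the much higher rate of I/Li exchange at low temperature and slow addition of the base to the cold substrate should secure.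

Step 6
Reactants: 15 3-methyl-4-(undec-10-en-1-yl)furan-2(5H)-one; 4 (S)-hept-6-en-2-yl acetate
Product: 16 (2S)-16-(4-methyl-5-oxo-2,5-dihydrofuran-3-yl)hexadec-6-en-2-yl acetate (E/Z mixture)
Conditions: 4 (2.5 equiv), Grubbs II (5 mol%), 1,4-benzoquinone (10 mol%), CH2Cl2, 40 °C
Reagents that add atoms: none
Why: Olefin cross-metathesis of two unhindered terminal alkenes with a ruthenium carbene should join the fragments with loss of ethene, the tetrasubstituted electron-poor furanone alkene being inert, and the E/Z mixture is of no consequence because the alkene is hydrogenated next.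

Step 7
Reactants: 16 (2S)-16-(4-methyl-5-oxo-2,5-dihydrofuran-3-yl)hexadec-6-en-2-yl acetate
Product: 17 (2S)-16-(4-methyl-5-oxo-2,5-dihydrofuran-3-yl)hexadecan-2-yl acetate (target)
Conditions: H2 (1 atm), RhCl(PPh3)3 (5 mol%), benzene–EtOH, rt
Reagents that add atoms: none
Why: Homogeneous hydrogenation with Wilkinson's catalyst reduces 1,2-disubstituted alkenes but not the tetrasubstituted conjugated C3=C4 bond of the furanone, and does not cleave the allylic C5–O bond or affect the stereocentre.

**Compound list**

1 | (S)-propylene oxide | C[C@H]1CO1 | starting material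
2 | but-3-en-1-ylmagnesium bromide | C=CCC[Mg]Br | starting material
3 | (S)-hept-6-en-2-ol | C[C@H](O)CCCC=C | intermediate
4 | (S)-hept-6-en-2-yl acetate | CC(=O)O[C@@H](C)CCCC=C | intermediate
5 | 11-bromoundec-1-ene | C=CCCCCCCCCCBr | starting material
6 | but-2-yn-1-ol | CC#CCO | starting material
7 | undec-10-en-1-ylmagnesium bromide | C=CCCCCCCCCC[Mg]Br | intermediate
8 | 3-methyl-4-(undec-10-en-1-yl)-2,5-dihydro-1,2-oxamagnesole (cyclic alkenylmagnesium alkoxide) | CC1=C(CCCCCCCCCC=C)CO[Mg]1 | intermediate
9 | (Z)-3-iodo-2-(undec-10-en-1-yl)but-2-en-1-ol (I cis to CH2OH) | C/C(I)=C(/CO)CCCCCCCCCC=C | intermediate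
10 | (Z)-3-iodo-2-(undec-10-en-1-yl)but-2-en-1-yl methanesulfonate | C/C(I)=C(/COS(C)(=O)=O)CCCCCCCCCC=C | intermediate
11 | (Z)-12-(chloromethyl)-13-iodotetradeca-1,12-diene (I cis to CH2Cl) | C/C(I)=C(/CCl)CCCCCCCCCC=C | intermediate
12 | carbon dioxide | O=C=O | starting material
13 | [(2E)-3-(chloromethyl)tetradeca-2,13-dien-2-yl]lithium (Li cis to CH2Cl) | C/C([Li])=C(/CCl)CCCCCCCCCC=C | intermediate
14 | lithium (2Z)-3-(chloromethyl)-2-methyltetradeca-2,13-dienoate (carboxylate cis to CH2Cl) | C/C(C(=O)[O-])=C(/CCl)CCCCCCCCCC=C.[Li+] | intermediate
15 | 3-methyl-4-(undec-10-en-1-yl)furan-2(5H)-one | CC1=C(CCCCCCCCCC=C)COC1=O | intermediate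
16 | (2S)-16-(4-methyl-5-oxo-2,5-dihydrofuran-3-yl)hexadec-6-en-2-yl acetate (E/Z mixture) | CC(=O)O[C@@H](C)CCCC=CCCCCCCCCCC1=C(C)C(=O)OC1 | intermediate
17 | (2S)-16-(4-methyl-5-oxo-2,5-dihydrofuran-3-yl)hexadecan-2-yl acetate | CC(=O)O[C@@H](C)CCCCCCCCCCCCCCC1=C(C)C(=O)OC1 | target

**Step count and risks**

Total steps: 7. Longest linear sequence: 5 steps (steps 3 to 7, from 5 and 6); the side branch is steps 1 and 2.

Steps most likely to fail:

1. Step 5. tert-Butyllithium may attack the allylic chloride (substitution or elimination) before the exchange is complete. The alkenyllithium may couple with unreacted chloride or add to the carboxylate already formed if CO2 is in short supply. Ring closure of the lithium carboxylate may be slow. Fallback: from 9, palladium-catalysed carbonylative lactonisation of the (Z)-iodoallylic alcohol (Pd(PPh3)4, CO 1 atm, Et3N, MeCN, 60 °C) should give 15 directly, the alcohol oxygen becoming the ring oxygen. Step 4 is then not needed and no new compound is made (F0).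

2. Step 3. Carbomagnesiation with a primary alkyl Grignard reagent may be sluggish, may lose regio- or anti-selectivity, and iodine may add to the terminal alkene. Fallback: from 5, alkylation of ethyl acetoacetate (NaH, THF–DMF) should give ethyl 2-acetyltridec-12-enoate F1. Chelation-controlled enol triflation (Tf2O, aq LiOH, toluene, 0 °C) should give ethyl (Z)-2-(undec-10-en-1-yl)-3-(trifluoromethylsulfonyloxy)but-2-enoate F2. Nickel-catalysed triflate-to-iodide exchange (NaI, Ni(OAc)2/cod cat., DMA–THF) should give ethyl (Z)-3-iodo-2-(undec-10-en-1-yl)but-2-enoate F3. Reduction with DIBAL-H (CH2Cl2, −78 °C) returns to 9.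

3. Step 6. The metathesis may give a statistical spread with much homodimer, and ruthenium hydride species may shift the double bonds and so produce chain-shortened homologues that are hard to separate. Fallback: from 15, radical anti-Markovnikov addition of HBr (HBr, dibenzoyl peroxide, hexane) should give 4-(11-bromoundecyl)-3-methylfuran-2(5H)-one F4. Commercial (S)-pent-4-en-2-ol is acetylated to (S)-pent-4-en-2-yl acetate F5 and hydroborated with 9-BBN to (S)-5-(9-borabicyclo[3.3.1]nonan-9-yl)pentan-2-yl acetate F6. Alkyl–alkyl Suzuki coupling of F4 with F6 (Pd(OAc)2, PCy3, K3PO4·H2O, THF, rt) should give 17 directly, so steps 6 and 7 are bypassed.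

**Further compounds**

F0 | step 5 | none | none
F1 | step 3 | ethyl 2-acetyltridec-12-enoate | CCOC(=O)C(CCCCCCCCCC=C)C(C)=O
F2 | step 3 | ethyl (Z)-2-(undec-10-en-1-yl)-3-(trifluoromethylsulfonyloxy)but-2-enoate | CCOC(=O)/C(CCCCCCCCCC=C)=C(/C)OS(=O)(=O)C(F)(F)F
F3 | step 3 | ethyl (Z)-3-iodo-2-(undec-10-en-1-yl)but-2-enoate | CCOC(=O)/C(CCCCCCCCCC=C)=C(/C)I
F4 | step 6 | 4-(11-bromoundecyl)-3-methylfuran-2(5H)-one | CC1=C(CCCCCCCCCCCBr)COC1=O
F5 | step 6 | (S)-pent-4-en-2-yl acetate | CC(=O)O[C@@H](C)CC=C
F6 | step 6 | (S)-5-(9-borabicyclo[3.3.1]nonan-9-yl)pentan-2-yl acetate | CC(=O)O[C@@H](C)CCCB1C2CCCC1CCC2
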